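If you want a quick number for the flask with 0.800 equiv of L, don't scale the curves. Ask what share of the L charged stands as E at the top of each run. Q is the substrate, L the reagent, and E their mono adduct.

in all of them: Q 0.99 M

| flask | L | remark | time |
|---|---|---|---|
| winter | 1.1 equiv | run made earlier |  |
| dusk | 1.8 equiv | run made earlier |  |
| flask | 0.800 equiv |  | 30 min |

- winter (time / min: E / %, Q / %): 0.250: 24.8, 61.0; 1.00: 23.5, 30.5; 5.00: 15.0, 2.5; 25.0: 7.5, 0.1
- dusk (time / min: E / %, Q / %): 0.250: 35.1, 45.0; 1.00: 33.2, 15.0; 5.00: 16.9, 0.6; 25.0: 2.9, 0.3

(scatter of a reading: 0.3 percentage points)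

- when, up to 30 min, the flask holds most E
- the amount of E, in percent of the Q charged, at that time
- earliest time at which at least nineteen twentieths of that best amount are there, in min
- latest time at which they still are, in min



Call y the yield on L: the top E reading as a fraction of the L charged, both counted against the Q charged. The winter run, read at 0.250 min, gives y = 0.225. The dusk run, read at 0.250 min, gives 0.195. So y is lower with more L, and it drops by m = 0.0435 per equivalent of L. That is a reading, with the scatter of both runs in it.

Winter's y applied to the flask gives a first answer of 18.0%. But the flask has less L than winter, so go round once more: m lifts y to 0.239, and my reckoning for the top is 19.1%.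

The forecast is higher than my figure: 20.5% at 0.45 min, with the window from 0.2 min to 1.1 min, since “The top is broad”. For the times I have nothing of my own to set beside it.

The flask reaches 19.5% at 0.396 min, and the window asked for runs from 0.198 min to 0.873 min.

    Q + L → E (k = 0.0662 L mol⁻¹ s⁻¹)
    L + E → X (k = 0.0224 L mol⁻¹ s⁻¹)
    L + X → D (k = 0.307 L mol⁻¹ s⁻¹)
    L ⇌ G (K = 3.20, k = 0.135 s⁻¹)
    Q + E → J (k = 0.0295 L mol⁻¹ s⁻¹)

So y in the flask is 0.244, against the 0.239 reckoned. One part of why y stays this low is the step from Q + E to J: run without it, the flask's highest E is 51.6% instead of 19.5%. For the neighbour flask with 0.320 equiv of L, m lifts y to 0.259, which gives 8.30%. Computed, that neighbour reaches 8.41%, and L, its limiting reagent, is down to 0% at 30.0 min, with 39% of Q left.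

The runs stem from a simulated flask with made-up constants, and the scatter is random.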